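The strategy rests on ring B of the naphthalene (C1 aryl, C2 benzyl, C3–OH, C4–H, fused to ring A at C4a/C8a). Its C3(–O)=C4(–H) pair is an enol-type double bond conjugated to ring A, and olefin metathesis can make this one bond while the crowded C1 and C2 are still sp3.
Target ⇐ removal of five O-benzyl groups ⇐ fully protected naphthalene ⇐ loss of the C1 oxygen and C2–H from a 3-benzyloxy-1,2-dihydronaphthalene.
C3=C4 ⇐ ring-closing metathesis of a styrene (C4) with a benzyl enol ether (C3) ⇐ methylenation of a benzyl ester ⇐ C1–C2 aldol addition of a benzyl 3-arylpropanoate enolate to a 2-vinylbenzophenone.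
Benzophenone ⇐ aryl Grignard addition (C1–aryl), oxidation and Stille vinylation (C4a–C4) on brominated O-benzylsyringaldehyde. Ring A, the C1 aryl ring and the catechol ring are bought; ring B is the only ring formed, and it is formed last.
The enol ether oxygen carries benzyl because ionisation at the doubly benzylic C1 should outrun enol ether hydrolysis and would lock any O-alkyl group on C3. A methyl group there could not be removed selectively, whereas benzyl leaves with the others; C1–O is kept as a trimethylsilyl ether to block retro-aldol.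
Key step: step 11

Remark on numbering: the naphthalene locants above (C1 aryl, C2 benzyl, C3 O, C5 OMe, C6 O, C7 OMe) are used for all bicyclic compounds.
Remark on stereochemistry: the target SMILES carries no stereodescriptor, so the hindered C1–aryl axis is treated as configurationally undefined and is not controlled.
Remark on supply: 4-bromo-3-methoxyphenol is taken as a commercial compound.

Step 1
Reactants: 1 syringaldehyde (4-hydroxy-3,5-dimethoxybenzaldehyde)
Product: 2 4-(benzyloxy)-3,5-dimethoxybenzaldehyde
Conditions: BnBr, K2CO3, DMF, 60 °C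
Reagents that add atoms: benzyl bromide, BrCc1ccccc1
Why: Williamson ether synthesis, in which the acidic para-formyl phenoxide is the only nucleophile present and is alkylated cleanly by benzyl bromide.

Step 2
Reactants: 2 4-(benzyloxy)-3,5-dimethoxybenzaldehyde
Product: 3 4-(benzyloxy)-2-bromo-3,5-dimethoxybenzaldehyde
Conditions: NBS (1 equiv.), DMF, rt, dark
Reagents that add atoms: N-bromosuccinimide, O=C1CCC(=O)N1Br
Why: Electrophilic aromatic bromination, in which the two free ring positions are equivalent and each is ortho to one methoxy group and para to the other, so one equivalent of NBS in a polar solvent should give a single monobromide without radical attack on the benzylic CH2.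

Step 3
Reactants: 4 4-bromo-3-methoxyphenol
Product: 5 4-(benzyloxy)-1-bromo-2-methoxybenzene
Conditions: BnBr, K2CO3, acetone, reflux
Reagents that add atoms: benzyl bromide, BrCc1ccccc1
Why: Williamson ether synthesis on the single free phenol, which fixes the OMe (ortho) and OBn (para) pattern relative to bromine without any selectivity problem.

Step 4
Reactants: 5 4-(benzyloxy)-1-bromo-2-methoxybenzene; 3 4-(benzyloxy)-2-bromo-3,5-dimethoxybenzaldehyde
Product: 8 [4-(benzyloxy)-2-bromo-3,5-dimethoxyphenyl][4-(benzyloxy)-2-methoxyphenyl]methanol (racemic), via arylmagnesium bromide 6 (not isolated), via bromomagnesium alkoxide 7 (not isolated)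
Conditions: Mg, THF, reflux; then 3, THF, 0 °C → rt; aq NH4Cl
Reagents that add atoms: none
Why: Grignard addition to a non-enolisable aldehyde, which is much faster than any halogen–magnesium exchange with the aryl bromide of 3, and the racemic carbinol centre is erased in step 5.

Step 5
Reactants: 8 [4-(benzyloxy)-2-bromo-3,5-dimethoxyphenyl][4-(benzyloxy)-2-methoxyphenyl]methanol
Product: 9 [4-(benzyloxy)-2-bromo-3,5-dimethoxyphenyl][4-(benzyloxy)-2-methoxyphenyl]methanone
Conditions: Dess–Martin periodinane, CH2Cl2, rt
Reagents that add atoms: none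
Why: Dess–Martin oxidation converts the hindered secondary benzhydrol to the diaryl ketone under nearly neutral conditions that should not ionise the electron-rich carbinol.

Step 6
Reactants: 9 [4-(benzyloxy)-2-bromo-3,5-dimethoxyphenyl][4-(benzyloxy)-2-methoxyphenyl]methanone
Product: 10 [4-(benzyloxy)-3,5-dimethoxy-2-vinylphenyl][4-(benzyloxy)-2-methoxyphenyl]methanone
Conditions: Bu3SnCH=CH2, Pd(PPh3)4 (cat.), toluene, 100 °C
Reagents that add atoms: tributyl(vinyl)stannane, C=C[Sn](CCCC)(CCCC)CCCC
Why: Stille coupling, in which the ortho aroyl group helps oxidative addition of zerovalent palladium to the flanked C–Br bond and the vinyl group transfers from tin in preference to butyl.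

Step 7
Reactants: 11 3-(3,4-dihydroxyphenyl)propanoic acid
Product: 12 benzyl 3-[3,4-bis(benzyloxy)phenyl]propanoate
Conditions: BnBr (excess), K2CO3, DMF, 60 °C
Reagents that add atoms: benzyl bromide, BrCc1ccccc1
Why: Threefold O-alkylation (Williamson ether synthesis of both phenols and carboxylate alkylation) in one operation, which also places on the ester oxygen the benzyl group that later sits on C3–O.

Step 8
Reactants: 12 benzyl 3-[3,4-bis(benzyloxy)phenyl]propanoate; 10 [4-(benzyloxy)-3,5-dimethoxy-2-vinylphenyl][4-(benzyloxy)-2-methoxyphenyl]methanone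
Product: 15 benzyl 3-[4-(benzyloxy)-3,5-dimethoxy-2-vinylphenyl]-3-[4-(benzyloxy)-2-methoxyphenyl]-2-[3,4-bis(benzyloxy)benzyl]-3-hydroxypropanoate (racemic, both diastereomers), via lithium enolate 13 (not isolated), via lithium aldolate 14 (not isolated)
Conditions: LiN(iPr)2, THF, −78 °C; then 10, −78 → −50 °C; AcOH, −78 °C; crude product kept on Et3N-washed silica
Reagents that add atoms: none
Why: Aldol addition of a lithium ester enolate (used in excess) to a non-enolisable diaryl ketone whose ortho methoxy group can chelate lithium, with a cold acetic acid quench to protonate the aldolate before it reverts; C1 and C2 are set without control as a racemic diastereomer mixture because both are destroyed in step 12.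

Step 9
Reactants: 15 the β-hydroxy benzyl ester of step 8
Product: 16 benzyl 3-[4-(benzyloxy)-3,5-dimethoxy-2-vinylphenyl]-3-[4-(benzyloxy)-2-methoxyphenyl]-2-[3,4-bis(benzyloxy)benzyl]-3-(trimethylsilyloxy)propanoate (racemic, both diastereomers)
Conditions: N-(trimethylsilyl)imidazole, CH2Cl2, rt
Reagents that add atoms: N-(trimethylsilyl)imidazole, C[Si](C)(C)n1ccnc1
Why: O-silylation by silyl transfer from imidazole, a method that reaches tertiary diarylcarbinols next to a branched carbon without acid or strong base, so the carbinol neither ionises nor reverts and can no longer quench the titanium reagent of step 10.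

Step 10
Reactants: 16 the silylated benzyl ester of step 9
Product: 17 1-[4-(benzyloxy)-3,5-dimethoxy-2-vinylphenyl]-1-[4-(benzyloxy)-2-methoxyphenyl]-3-(benzyloxy)-2-[3,4-bis(benzyloxy)benzyl]-1-(trimethylsilyloxy)but-3-ene (racemic, both diastereomers)
Conditions: Cp2TiCH2ClAlMe2 (Tebbe reagent, toluene solution), THF, pyridine (trace), −40 °C → rt; aq NaOH; basic Al2O3
Reagents that add atoms: Tebbe reagent Cp2TiCH2ClAlMe2, C[Al](C)[CH2-].[Cl-].[Ti+4].c1cc[cH-]c1.c1cc[cH-]c1
Why: Tebbe methylenation, in which the titanium methylidene released by the Lewis basic medium adds to the only carbonyl group and the oxatitanacyclobutane collapses to the benzyl enol ether, while exchange with the styrene CH2 is degenerate and harmless.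

Step 11
Reactants: 17 the styrene–benzyl enol ether diene of step 10
Product: 18 1-[4-(benzyloxy)-2-methoxyphenyl]-3,6-bis(benzyloxy)-2-[3,4-bis(benzyloxy)benzyl]-5,7-dimethoxy-1-(trimethylsilyloxy)-1,2-dihydronaphthalene (racemic, both diastereomers)
Conditions: second-generation Grubbs catalyst RuCl2(=CHPh)(PCy3)(H2IMes) (cat.), toluene (high dilution), 80 °C, Ar purge; Et3N-washed silica
Reagents that add atoms: none
Why: The ruthenium benzylidene first exchanges with the monosubstituted styrene terminus to put the metal on C4, this alkylidene adds [2+2] across the 1,1-disubstituted benzyl enol ether with ruthenium on the CH2 end, and cycloreversion leaves the C3=C4 bond and a ruthenium methylidene that reloads on the next styrene with loss of ethylene. The closest known reaction type is enol ether–olefin ring-closing metathesis of 2-alkoxy- and 2-silyloxy-1,7-dienes, which gives carbocyclic enol ethers with the same catalyst class, and metathesis followed by elimination is an established entry to phenols and naphthols. Ring B closes as a six-membered carbocycle from a 1,7-diene whose four linking atoms C4a, C8a, C1 and C2 are already in place, the new double bond lying inside the ring. No stereocentre is created and C1 and C2 are not touched, so both diastereomers of 17 are carried through as the corresponding diastereomers of 18. The step needs loading at the styrene rather than formation of an inert alkoxycarbene, and ring closure rather than dimerisation: the first is secured by the 1,1-disubstitution of the enol ether, which offers ruthenium only its CH2 end, the second by high dilution, the rigid ortho-arene link and the fully substituted C1 that presses the two olefins together. The C5 methoxy group can hold the C4 alkylidene as a chelate of the alkoxybenzylidene kind, which is the reason for working at 80 °C, and the silyl ether keeps the C1 oxygen from ionising or binding the metal.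

Step 12
Reactants: 18 the 3-benzyloxy-1,2-dihydronaphthalene of step 11
Product: 19 1-[4-(benzyloxy)-2-methoxyphenyl]-3,6-bis(benzyloxy)-2-[3,4-bis(benzyloxy)benzyl]-5,7-dimethoxynaphthalene
Conditions: camphorsulfonic acid (cat.), CH2Cl2, 0 °C → rt
Reagents that add atoms: none
Why: Acid-catalysed E1 elimination (dehydrative aromatisation), in which the C1–O bond ionises to a cation stabilised by ring A and the 2,4-dialkoxyphenyl group, loss of the C2 proton creates C1=C2 and the aromatic ring B, both stereocentres vanish, and any competing enol ether hydrolysis only gives the C3 naphthol that converges in step 13.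

Step 13
Reactants: 19 the pentabenzyl naphthalene of step 12
Product: 20 3-(3,4-dihydroxybenzyl)-4-(4-hydroxy-2-methoxyphenyl)-6,8-dimethoxynaphthalene-2,7-diol (CNP0000244.0; in the working numbering C1 aryl, C2 benzyl, C3 and C6 OH, C5 and C7 OMe)
Conditions: H2 (1 atm), Pd/C, EtOAc–MeOH, rt; work-up under Ar
Reagents that add atoms: none
Why: Catalytic hydrogenolysis should cleave all five aryl benzyl ethers to toluene while the aryl methyl ethers, the diarylmethane C–C bond and the naphthalene core stay intact.

Compound list
1 | syringaldehyde | COc1cc(C=O)cc(OC)c1O | starting material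
2 | 4-(benzyloxy)-3,5-dimethoxybenzaldehyde | COc1cc(C=O)cc(OC)c1OCc1ccccc1 | intermediate
3 | 4-(benzyloxy)-2-bromo-3,5-dimethoxybenzaldehyde | COc1cc(C=O)c(Br)c(OC)c1OCc1ccccc1 | intermediate
4 | 4-bromo-3-methoxyphenol | COc1cc(O)ccc1Br | starting material
5 | 4-(benzyloxy)-1-bromo-2-methoxybenzene | COc1cc(OCc2ccccc2)ccc1Br | intermediate
6 | [4-(benzyloxy)-2-methoxyphenyl]magnesium bromide (not isolated) | COc1cc(OCc2ccccc2)ccc1[Mg]Br | intermediate
7 | bromomagnesium alkoxide of 8 (racemic, not isolated) | COc1cc(OCc2ccccc2)ccc1C(O[Mg]Br)c1cc(OC)c(OCc2ccccc2)c(OC)c1Br | intermediate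
8 | [4-(benzyloxy)-2-bromo-3,5-dimethoxyphenyl][4-(benzyloxy)-2-methoxyphenyl]methanol (racemic) | COc1cc(OCc2ccccc2)ccc1C(O)c1cc(OC)c(OCc2ccccc2)c(OC)c1Br | intermediate
9 | [4-(benzyloxy)-2-bromo-3,5-dimethoxyphenyl][4-(benzyloxy)-2-methoxyphenyl]methanone | COc1cc(OCc2ccccc2)ccc1C(=O)c1cc(OC)c(OCc2ccccc2)c(OC)c1Br | intermediate
10 | [4-(benzyloxy)-3,5-dimethoxy-2-vinylphenyl][4-(benzyloxy)-2-methoxyphenyl]methanone | COc1cc(OCc2ccccc2)ccc1C(=O)c1cc(OC)c(OCc2ccccc2)c(OC)c1C=C | intermediate
11 | 3-(3,4-dihydroxyphenyl)propanoic acid | OC(=O)CCc1ccc(O)c(O)c1 | starting material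
12 | benzyl 3-[3,4-bis(benzyloxy)phenyl]propanoate | O=C(CCc1ccc(OCc2ccccc2)c(OCc2ccccc2)c1)OCc1ccccc1 | intermediate
13 | lithium enolate of 12 (double-bond geometry of no consequence, not isolated) | [Li]OC(=CCc1ccc(OCc2ccccc2)c(OCc2ccccc2)c1)OCc1ccccc1 | intermediate
14 | lithium aldolate of 15 (racemic, both diastereomers, one drawn; not isolated) | C=Cc1c(OC)c(OCc2ccccc2)c(OC)cc1[C@](O[Li])(c1ccc(OCc2ccccc2)cc1OC)[C@H](Cc1ccc(OCc2ccccc2)c(OCc2ccccc2)c1)C(=O)OCc1ccccc1 | intermediate
15 | benzyl 3-[4-(benzyloxy)-3,5-dimethoxy-2-vinylphenyl]-3-[4-(benzyloxy)-2-methoxyphenyl]-2-[3,4-bis(benzyloxy)benzyl]-3-hydroxypropanoate (racemic, both diastereomers, one drawn) | C=Cc1c(OC)c(OCc2ccccc2)c(OC)cc1[C@](O)(c1ccc(OCc2ccccc2)cc1OC)[C@H](Cc1ccc(OCc2ccccc2)c(OCc2ccccc2)c1)C(=O)OCc1ccccc1 | intermediate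
16 | trimethylsilyl ether of 15 (racemic, both diastereomers, one drawn) | C=Cc1c(OC)c(OCc2ccccc2)c(OC)cc1[C@](O[Si](C)(C)C)(c1ccc(OCc2ccccc2)cc1OC)[C@H](Cc1ccc(OCc2ccccc2)c(OCc2ccccc2)c1)C(=O)OCc1ccccc1 | intermediate
17 | 1-[4-(benzyloxy)-3,5-dimethoxy-2-vinylphenyl]-1-[4-(benzyloxy)-2-methoxyphenyl]-3-(benzyloxy)-2-[3,4-bis(benzyloxy)benzyl]-1-(trimethylsilyloxy)but-3-ene (racemic, both diastereomers, one drawn) | C=Cc1c(OC)c(OCc2ccccc2)c(OC)cc1[C@](O[Si](C)(C)C)(c1ccc(OCc2ccccc2)cc1OC)[C@H](Cc1ccc(OCc2ccccc2)c(OCc2ccccc2)c1)C(=C)OCc1ccccc1 | intermediate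
18 | 1-[4-(benzyloxy)-2-methoxyphenyl]-3,6-bis(benzyloxy)-2-[3,4-bis(benzyloxy)benzyl]-5,7-dimethoxy-1-(trimethylsilyloxy)-1,2-dihydronaphthalene (racemic, both diastereomers, same relative configuration drawn as in 17) | c1ccccc1COC1=Cc2c(OC)c(OCc3ccccc3)c(OC)cc2[C@](O[Si](C)(C)C)(c2ccc(OCc3ccccc3)cc2OC)[C@@H]1Cc1ccc(OCc2ccccc2)c(OCc2ccccc2)c1 | intermediate
19 | 1-[4-(benzyloxy)-2-methoxyphenyl]-3,6-bis(benzyloxy)-2-[3,4-bis(benzyloxy)benzyl]-5,7-dimethoxynaphthalene | COc1cc(OCc2ccccc2)ccc1-c1c(Cc2ccc(OCc3ccccc3)c(OCc3ccccc3)c2)c(OCc2ccccc2)cc2c(OC)c(OCc3ccccc3)c(OC)cc12 | intermediate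
20 | 3-(3,4-dihydroxybenzyl)-4-(4-hydroxy-2-methoxyphenyl)-6,8-dimethoxynaphthalene-2,7-diol (CNP0000244.0) | COc1cc(O)ccc1-c1c(Cc2ccc(O)c(O)c2)c(O)cc2c(OC)c(O)c(OC)cc12 | target

Total step count: 13.
Longest linear sequence: 11 steps (1, 2, 4, 5, 6, 8, 9, 10, 11, 12, 13, from syringaldehyde).

Steps most likely to fail

**Risk 1, step 11 (ring-closing metathesis).**
- What may go wrong: ruthenium may load slowly on the doubly ortho-substituted styrene. The alkylidene may rest as a methoxy chelate, and the catalyst may decay before the hindered enol ether is engaged. The diene would then be returned or the styrene would dimerise.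
- Fallback: it sets out from 16 and comes back at 18, and it needs neither the acyclic enol ether nor ruthenium. Ester 16 is treated with the titanium ethylidene made from TiCl4, Zn, PbCl2 (cat.), TMEDA and CH3CHBr2 (Takai–Utimoto reagent, THF–CH2Cl2, rt → 65 °C).
- How it closes the ring: the titanium alkylidene exchanges with the styrene with loss of propene. The resulting titanium benzylidene at C4 olefinates the benzyl ester carbonyl C3 within the molecule (olefinic ester cyclisation, a stoichiometric carbonyl–olefin metathesis). This closes the same C3=C4 bond, and the carbonyl oxygen ends on titanium.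

**Risk 2, step 8 (aldol addition).**
- What may go wrong: attack may be slow at a carbonyl flanked by two ortho-substituted, electron-rich rings. The crowded aldolate may revert (retro-aldol) before it is protonated.
- Fallback: it sets out from 10 and comes back at 14, which is protonated to 15 as in step 8. It changes the order of bond formation.
- C1–C2 bond: commercial benzyl acetate is deprotonated (LiN(iPr)2, THF, −78 °C) to its lithium enolate F1. This is the least hindered ester enolate, and it adds to 10 to give the lithium aldolate F2.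
- Protection against reversal: a second equivalent of LiN(iPr)2 (−78 → −30 °C) converts F2 into the alkoxide–enolate dianion F3. F3 cannot revert because fragmentation would have to expel a doubly metalated ester.
- C2–CH2 bond: Fráter–Seebach alkylation of F3 with commercial 3,4-bis(benzyloxy)benzyl chloride (THF–DMPU) installs the benzyl group and gives 14.

**Risk 3, step 10 (ester methylenation).**
- What may go wrong: the titanium methylidene may attack slowly at an ester carbonyl that sits next to a branched carbon and a fully substituted carbon. The aluminium component may also ionise the C1–O bond.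
- Fallback: it sets out from 16 and comes back at 20. It replaces the alkyl enol ether by a silyl enol ether made through a ketone.
- Ketone: Me3SiCH2Li (pentane–THF, 0 °C) adds once to the benzyl ester to give the α-trimethylsilyl ketone F4, which is held in the flask in deprotonated form so that no second addition occurs. Methanol at work-up removes the C-silyl group to give the methyl ketone F5.
- Silyl enol ether: kinetic deprotonation at the methyl group (KN(SiMe3)2, THF, −78 °C) and O-silylation with TBSCl give the 2-silyloxy diene F6.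
- Ring closure: silyl enol ether–olefin ring-closing metathesis under the conditions of step 11 gives the cyclic silyl enol ether F7.
- End game: aqueous HF in MeCN removes both silyl groups and dehydrates to the tetrabenzyl 2-naphthol F8. Hydrogenolysis of F8 as in step 13 gives 20.

Further compounds
F0 | step 11 | none | none
F1 | step 8 | lithium enolate of benzyl acetate | [Li]OC(=C)OCc1ccccc1
F2 | step 8 | lithium alkoxide of benzyl 3-[4-(benzyloxy)-3,5-dimethoxy-2-vinylphenyl]-3-[4-(benzyloxy)-2-methoxyphenyl]-3-hydroxypropanoate (racemic) | C=Cc1c(OC)c(OCc2ccccc2)c(OC)cc1C(O[Li])(CC(=O)OCc1ccccc1)c1ccc(OCc2ccccc2)cc1OC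
F3 | step 8 | dilithium alkoxide–enolate dianion of the same ester (racemic) | C=Cc1c(OC)c(OCc2ccccc2)c(OC)cc1C(O[Li])(C=C(O[Li])OCc1ccccc1)c1ccc(OCc2ccccc2)cc1OC
F4 | step 10 | 4-[4-(benzyloxy)-3,5-dimethoxy-2-vinylphenyl]-4-[4-(benzyloxy)-2-methoxyphenyl]-3-[3,4-bis(benzyloxy)benzyl]-1-(trimethylsilyl)-4-(trimethylsilyloxy)butan-2-one (racemic, both diastereomers, one drawn) | C=Cc1c(OC)c(OCc2ccccc2)c(OC)cc1[C@](O[Si](C)(C)C)(c1ccc(OCc2ccccc2)cc1OC)[C@H](Cc1ccc(OCc2ccccc2)c(OCc2ccccc2)c1)C(=O)C[Si](C)(C)C
F5 | step 10 | 4-[4-(benzyloxy)-3,5-dimethoxy-2-vinylphenyl]-4-[4-(benzyloxy)-2-methoxyphenyl]-3-[3,4-bis(benzyloxy)benzyl]-4-(trimethylsilyloxy)butan-2-one (racemic, both diastereomers, one drawn) | C=Cc1c(OC)c(OCc2ccccc2)c(OC)cc1[C@](O[Si](C)(C)C)(c1ccc(OCc2ccccc2)cc1OC)[C@H](Cc1ccc(OCc2ccccc2)c(OCc2ccccc2)c1)C(C)=O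
F6 | step 10 | 3-(tert-butyldimethylsilyloxy) analogue of 17 (racemic, both diastereomers, one drawn) | C=Cc1c(OC)c(OCc2ccccc2)c(OC)cc1[C@](O[Si](C)(C)C)(c1ccc(OCc2ccccc2)cc1OC)[C@H](Cc1ccc(OCc2ccccc2)c(OCc2ccccc2)c1)C(=C)O[Si](C)(C)C(C)(C)C
F7 | step 10 | 3-(tert-butyldimethylsilyloxy) analogue of 18 (racemic, both diastereomers, one drawn) | CC(C)(C)[Si](C)(C)OC1=Cc2c(OC)c(OCc3ccccc3)c(OC)cc2[C@](O[Si](C)(C)C)(c2ccc(OCc3ccccc3)cc2OC)[C@@H]1Cc1ccc(OCc2ccccc2)c(OCc2ccccc2)c1
F8 | step 10 | 1-[4-(benzyloxy)-2-methoxyphenyl]-6-(benzyloxy)-2-[3,4-bis(benzyloxy)benzyl]-5,7-dimethoxynaphthalen-3-ol (working numbering) | COc1cc(OCc2ccccc2)ccc1-c1c(Cc2ccc(OCc3ccccc3)c(OCc3ccccc3)c2)c(O)cc2c(OC)c(OCc3ccccc3)c(OC)cc12
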